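**Plan**

1. Numbering follows abietane: ring C is the hydroxyquinone (C8, C9, C11–C14), ring B is C5–C10, and the isopropenyl group (C4, C18, C19) together with the propanoate chain (C1–C3) is read as an opened ring A.
2. Retrosynthesis cuts, in order: the C12 O–methyl bond; the C3–C4 bond in the reconnecting sense (isopropenyl plus methyl ester from an ε-lactone, from a 4,4-dimethyl-3-ketone, ring A being a temporary ring); C5–H and C7=O back to a 5-en-7-one and then a C7 methylene; last, C7–C8 and C9–C10 together.
3. The enabling feature is that C8=C9 is a quinone double bond between the C11 and C14 carbonyls (a 2π partner), while C7–C6–C5–C10 becomes a vinylcyclohexene diene once C10 and C5 are tied into ring A.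
4. Forward: ring C (sulfinylquinone 5) and ring A (dienone 11) are made separately, ring B closes in step 9, C7 is oxidised and C5 hydrogenated, then ring A is opened and the C12 ether hydrolysed.
5. Stereochemistry: C10 comes from the sulfur stereocentre of a p-tolylsulfinyl auxiliary that leaves in the same step; C5 comes from hydrogenation anti to the C10 methyl on the rigid ring A/ring B system.

Key step: step 9

Assumption: the facial sense of step 9 is taken from the non-chelated, dipole-minimised rotamer of the sulfinylquinone; if the opposite sense were found, the mirror-image menthyl sulfinate would be used in step 3.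

**Route**

Step 1
Reactants: 1 1,2,4-trimethoxybenzene
Product: 2 2-(2,3,6-trimethoxyphenyl)propan-2-ol
Conditions: n-BuLi, THF, 0 °C; acetone, −78 to 20 °C; H2O
Reagents that add atoms: acetone, CC(C)=O
Why: directed ortho-lithiation should occur at the C–H flanked by two methoxy groups, and the aryllithium then adds 1,2 to acetone.

Step 2
Reactants: 2 2-(2,3,6-trimethoxyphenyl)propan-2-ol
Product: 3 2-isopropyl-1,3,4-trimethoxybenzene
Conditions: Et3SiH, CF3CO2H, CH2Cl2, 0 to 20 °C
Reagents that add atoms: none
Why: ionic hydrogenation, in which the tertiary benzylic cation stabilised by two ortho methoxy groups takes hydride from the silane.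

Step 3
Reactants: 3 2-isopropyl-1,3,4-trimethoxybenzene
Product: 4 (S)-2-isopropyl-1,3,4-trimethoxy-5-(p-tolylsulfinyl)benzene
Conditions: n-BuLi, TMEDA, THF, 0 °C; then added to (1R,2S,5R)-menthyl (S)-p-toluenesulfinate, THF, −78 °C; H2O
Reagents that add atoms: (1R,2S,5R)-menthyl (S)-p-toluenesulfinate, CC(C)[C@@H]1CC[C@@H](C)C[C@H]1O[S@](=O)c1ccc(C)cc1
Why: ortho-lithiation is expected at C5 (one ortho and two meta methoxy groups, whereas the other ring hydrogen has a deactivating para methoxy group), and the Andersen sulfoxide synthesis substitutes at sulfur with inversion to give the (S)-sulfoxide.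

Step 4
Reactants: 4 (S)-2-isopropyl-1,3,4-trimethoxy-5-(p-tolylsulfinyl)benzene
Product: 5 (S)-2-isopropyl-3-methoxy-5-(p-tolylsulfinyl)-1,4-benzoquinone
Conditions: (NH4)2Ce(NO3)6, MeCN–H2O, 20 °C
Reagents that add atoms: water, O
Why: oxidative demethylation of the para-dimethoxy pair by tetravalent cerium should give the p-quinone while the sulfoxide and the third methoxy group survive.

Step 5
Reactants: 6 2-methylcyclohexane-1,3-dione
Product: 7 3-ethoxy-2-methylcyclohex-2-en-1-one
Conditions: EtOH, p-TsOH (cat.), toluene, reflux, Dean–Stark trap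
Reagents that add atoms: ethanol, CCO
Why: acid-catalysed enol ether formation of a cyclic 1,3-dione (vinylogous esterification) driven by removal of water.

Step 6
Reactants: 7 3-ethoxy-2-methylcyclohex-2-en-1-one
Product: 8 rac-3-ethoxy-2,6-dimethylcyclohex-2-en-1-one
Conditions: LDA, THF, −78 °C; MeI, −78 to 0 °C
Reagents that add atoms: iodomethane, CI
Why: kinetic α'-deprotonation of the vinylogous ester and C-methylation (Stork–Danheiser alkylation); the new stereocentre is left racemic because it becomes sp2 in step 8.

Step 7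
Reactants: 8 rac-3-ethoxy-2,6-dimethylcyclohex-2-en-1-one
Product: 10 rac-2,4-dimethyl-3-vinylcyclohex-2-en-1-one, via tertiary allylic alcohol 9 (not isolated)
Conditions: vinylmagnesium bromide, THF, 0 to 20 °C; then 1 M HCl, 20 °C
Reagents that add atoms: vinylmagnesium bromide, C=C[Mg]Br
Why: 1,2-addition to the vinylogous ester carbonyl followed by acid hydrolysis of the enol ether and loss of the allylic hydroxyl gives the transposed dienone (Stork–Danheiser carbonyl transposition).

Step 8
Reactants: 10 rac-2,4-dimethyl-3-vinylcyclohex-2-en-1-one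
Product: 11 2,2,4-trimethyl-3-vinylcyclohex-3-en-1-one
Conditions: t-BuOK, t-BuOH–THF, 0 °C; MeI, 0 to 20 °C
Reagents that add atoms: iodomethane, CI
Why: deconjugative α-alkylation, in which the thermodynamic extended dienolate (γ-deprotonation at C4) is methylated at the α-carbon, giving the α,α-dimethyl β,γ-unsaturated ketone whose ring double bond is now conjugated with the vinyl group.

Step 9
Reactants: 5 (S)-2-isopropyl-3-methoxy-5-(p-tolylsulfinyl)-1,4-benzoquinone; 11 2,2,4-trimethyl-3-vinylcyclohex-3-en-1-one
Product: 13 (10S)-12-methoxyabieta-5,8,12-triene-3,11,14-trione, via sulfinyl cycloadduct 12 (not isolated)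
Conditions: 11 (2.5 equiv), CH2Cl2, 0.9 GPa, 20 °C; then ambient pressure, 20 °C
Reagents that add atoms: none
Why: The sulfinyl group makes C8=C9 the only reactive 2π bond of 5 (C12=C13 is tetrasubstituted and donor-substituted), and an asynchronous normal-demand [4+2] cycloaddition with the s-cis diene C7=C6–C5=C10 of 11 should form C7–C8 and C9–C10; in adduct 12 the C9 sulfinyl group and H8 are cis, so syn-elimination of p-toluenesulfenic acid follows and restores the quinone. The closest known reaction type is the domino Diels–Alder/sulfoxide elimination of enantiopure 2-(p-tolylsulfinyl)-1,4-benzoquinones with semicyclic vinylcyclohexene dienes. Ring B is closed by intermolecular suprafacial [4+2] cycloaddition through an endo transition state, both ring bonds being made in the one event. The only stereocentre that survives, C10, is controlled by the sulfur stereocentre: in the rotamer with S–O anti to the C11 carbonyl the p-tolyl group covers one face, and endo addition to the face carrying the sulfur lone pair should give 10S from (S)-sulfur. The step needs regioselectivity, which is secured twice over, because the unsubstituted vinyl terminus C7 (larger HOMO coefficient, less hindered) bonds to C8, which is β both to the sulfinyl group and to the C11 carbonyl, the carbonyl not deactivated by the C12 methoxy donor. High pressure is chosen because C10 is a fully substituted diene terminus whose methyl group points into the diene.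

Step 10
Reactants: 13 (10S)-12-methoxyabieta-5,8,12-triene-3,11,14-trione
Product: 14 (10S)-12-methoxyabieta-5,8,12-triene-3,7,11,14-tetraone
Conditions: CrO3, 3,5-dimethylpyrazole, CH2Cl2, −20 °C
Reagents that add atoms: chromium trioxide, O=[Cr](=O)=O
Why: allylic oxidation of a 5-ene to the 5-en-7-one by the CrO3–3,5-dimethylpyrazole complex, at the only allylic CH2 (C7), which is further activated by the quinone.

Step 11
Reactants: 14 (10S)-12-methoxyabieta-5,8,12-triene-3,7,11,14-tetraone
Product: 16 (5R,10S)-12-methoxyabieta-8,12-diene-3,7,11,14-tetraone, via hydroquinone 15 (not isolated)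
Conditions: H2 (1 atm), Pd/C, EtOAc, 20 °C; filter; Ag2O, Et2O, 20 °C
Reagents that add atoms: none
Why: catalytic hydrogenation of the enone (the quinone is reduced to the hydroquinone at the same time and reoxidised by Ag2O) should deliver hydrogen to C5 from the α face, anti to the axial C10 methyl and the axial C4 methyl, giving the trans ring A/ring B junction.

Step 12
Reactants: 16 (5R,10S)-12-methoxyabieta-8,12-diene-3,7,11,14-tetraone
Product: 17 (5R,10S)-12-methoxy-7,11,14-trioxo-3,4-secoabieta-8,12-dieno-3,4-lactone
Conditions: mCPBA, CH2Cl2, 20 °C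
Reagents that add atoms: 3-chloroperbenzoic acid, O=C(OO)c1cccc(Cl)c1
Why: Baeyer–Villiger oxidation of the C3 ketone with migration of the tertiary C4, while the C7 ketone and the quinone are electron-poor and should not react with the peracid.

Step 13
Reactants: 17 (5R,10S)-12-methoxy-7,11,14-trioxo-3,4-secoabieta-8,12-dieno-3,4-lactone
Product: 18 methyl (5S,10S)-12-methoxy-7,11,14-trioxo-3,4-secoabieta-4(18),8,12-trien-3-oate
Conditions: p-TsOH·H2O, MeOH–CH2Cl2, 40 °C
Reagents that add atoms: methanol, CO
Why: acid-catalysed methanolysis of the ε-lactone with E1 loss of the tertiary C4 oxygen should give the methyl ester and the less hindered isopropenyl alkene, as known for ring A lactones of 4,4-dimethyl terpenoids; C5 and C10 are untouched.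

Step 14
Reactants: 18 methyl (5S,10S)-12-methoxy-7,11,14-trioxo-3,4-secoabieta-4(18),8,12-trien-3-oate
Product: 19 methyl (5S,10S)-12-hydroxy-7,11,14-trioxo-3,4-secoabieta-4(18),8,12-trien-3-oate (CNP0308749.1)
Conditions: 0.1 M aq NaOH (2 equiv), THF, 0 °C; then 1 M HCl
Reagents that add atoms: sodium hydroxide, [Na+].[OH-]
Why: addition–elimination of hydroxide at C12 of the methoxyquinone (a vinylogous ester) should be much faster than saponification of the unactivated methyl ester at 0 °C, and the hydroxyquinone anion formed resists further attack.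

**Compound list**

1 | 1,2,4-trimethoxybenzene | COc1ccc(OC)c(OC)c1 | starting material
2 | 2-(2,3,6-trimethoxyphenyl)propan-2-ol | COc1ccc(OC)c(OC)c1C(C)(C)O | intermediate
3 | 2-isopropyl-1,3,4-trimethoxybenzene | COc1ccc(OC)c(OC)c1C(C)C | intermediate
4 | (S)-2-isopropyl-1,3,4-trimethoxy-5-(p-tolylsulfinyl)benzene | COc1cc([S@@](=O)c2ccc(C)cc2)c(OC)c(OC)c1C(C)C | intermediate
5 | (S)-2-isopropyl-3-methoxy-5-(p-tolylsulfinyl)-1,4-benzoquinone | COC1=C(C(C)C)C(=O)C=C([S@@](=O)c2ccc(C)cc2)C1=O | intermediate
6 | 2-methylcyclohexane-1,3-dione | CC1C(=O)CCCC1=O | starting material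
7 | 3-ethoxy-2-methylcyclohex-2-en-1-one | CCOC1=C(C)C(=O)CCC1 | intermediate
8 | rac-3-ethoxy-2,6-dimethylcyclohex-2-en-1-one | CCOC1=C(C)C(=O)C(C)CC1 | intermediate
9 | 3-ethoxy-2,6-dimethyl-1-vinylcyclohex-2-en-1-ol (racemic diastereomer mixture) | CCOC1=C(C)C(O)(C=C)C(C)CC1 | intermediate
10 | rac-2,4-dimethyl-3-vinylcyclohex-2-en-1-one | C=CC1=C(C)C(=O)CCC1C | intermediate
11 | 2,2,4-trimethyl-3-vinylcyclohex-3-en-1-one | C=CC1=C(C)CCC(=O)C1(C)C | intermediate
12 | (10S)-12-methoxy-9β-[(S)-p-tolylsulfinyl]-8βH-abieta-5,12-diene-3,11,14-trione (endo adduct; H8, the C9 sulfinyl group and the C10 methyl cis) | CC1(C)C2=CC[C@H]3C(=O)C(C(C)C)=C(OC)C(=O)[C@@]3([S@@](=O)c4ccc(C)cc4)[C@@]2(C)CCC1=O | intermediate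
13 | (10S)-12-methoxyabieta-5,8,12-triene-3,11,14-trione | CC1(C)C2=CCC3=C(C(=O)C(OC)=C(C(C)C)C3=O)[C@@]2(C)CCC1=O | intermediate
14 | (10S)-12-methoxyabieta-5,8,12-triene-3,7,11,14-tetraone | CC1(C)C2=CC(=O)C3=C(C(=O)C(OC)=C(C(C)C)C3=O)[C@@]2(C)CCC1=O | intermediate
15 | (5R,10S)-11,14-dihydroxy-12-methoxyabieta-8,11,13-triene-3,7-dione | CC1(C)[C@@H]2CC(=O)c3c(O)c(C(C)C)c(OC)c(O)c3[C@@]2(C)CCC1=O | intermediate
16 | (5R,10S)-12-methoxyabieta-8,12-diene-3,7,11,14-tetraone (trans ring A/ring B junction) | CC1(C)[C@@H]2CC(=O)C3=C(C(=O)C(OC)=C(C(C)C)C3=O)[C@@]2(C)CCC1=O | intermediate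
17 | (5R,10S)-12-methoxy-7,11,14-trioxo-3,4-secoabieta-8,12-dieno-3,4-lactone (ε-lactone, ring oxygen between C3 and C4) | CC1(C)[C@@H]2CC(=O)C3=C(C(=O)C(OC)=C(C(C)C)C3=O)[C@@]2(C)CCC(=O)O1 | intermediate
18 | methyl (5S,10S)-12-methoxy-7,11,14-trioxo-3,4-secoabieta-4(18),8,12-trien-3-oate | C=C(C)[C@@H]1CC(=O)C2=C(C(=O)C(OC)=C(C(C)C)C2=O)[C@@]1(C)CCC(=O)OC | intermediate
19 | methyl (5S,10S)-12-hydroxy-7,11,14-trioxo-3,4-secoabieta-4(18),8,12-trien-3-oate (CNP0308749.1) | C=C(C)[C@@H]1CC(=O)C2=C(C(=O)C(O)=C(C(C)C)C2=O)[C@@]1(C)CCC(=O)OC | target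

**Totals and risks**

Total step count: 14. Longest linear sequence: 10 steps (steps 1–4 or 5–8, then 9–14).

Steps most likely to fail:

Step 9. The cycloaddition may stall because it joins the fully substituted diene terminus C10 to the sulfinyl-bearing carbon, or the sulfoxide may give poor facial control. The fallback sets out from 11 and 3 and returns at 13. Ketone 11 is reduced with catecholborane and (S)-2-methyl-CBS-oxazaborolidine (C18H20BNO) in toluene at −78 °C (Corey–Bakshi–Shibata reduction) to (R)-2,2,4-trimethyl-3-vinylcyclohex-3-en-1-ol F1. Arene 3 is oxidised with (NH4)2Ce(NO3)6 to 2-isopropyl-3-methoxy-1,4-benzoquinone F2, whose dienophile carbons carry only hydrogen. A thermal or high-pressure Diels–Alder reaction of F1 with F2 should give, with the same regiochemistry, the endo cycloadduct (3R,10R)-3-hydroxy-12-methoxy-8βH,9βH-abieta-5,12-diene-11,14-dione F3. Enolisation and oxidation (Et3N, then Ag2O) convert it to (3R,10S)-3-hydroxy-12-methoxyabieta-5,8,12-triene-11,14-dione F4. Because C3 is a stereocentre, the unwanted C10 epimer is a diastereomer and is removed by chromatography. Oxidation of F4 with Dess–Martin periodinane gives 13.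

Step 13. The tertiary cation at C4 may be trapped by methanol or water, or may lose the C5 proton to give the tetrasubstituted alkene instead of the isopropenyl group. The fallback sets out from 17 and returns at 18. Transesterification with K2CO3 in MeOH opens the lactone to methyl (5R,10S)-4-hydroxy-12-methoxy-7,11,14-trioxo-3,4-secoabieta-8,12-dien-3-oate F5. The tertiary alcohol is then dehydrated by syn-elimination with methyl N-(triethylammoniumsulfonyl)carbamate (Burgess reagent) in benzene at 50 °C, which should favour the methyl-derived terminal alkene and give 18.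

Step 14. Saponification of the side-chain methyl ester may compete with hydrolysis of the hindered C12 methoxy group. The fallback sets out from 18 and returns at 19. Both groups are hydrolysed with LiOH in THF–water to (5S,10S)-12-hydroxy-7,11,14-trioxo-3,4-secoabieta-4(18),8,12-trien-3-oic acid F6. The carboxylate, which is more nucleophilic than the delocalised hydroxyquinone anion, is then methylated selectively with MeI (1 equiv) and KHCO3 in DMF to give 19.

**Further compounds**

F1 | step 9 | (R)-2,2,4-trimethyl-3-vinylcyclohex-3-en-1-ol | C=CC1=C(C)CC[C@@H](O)C1(C)C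
F2 | step 9 | 2-isopropyl-3-methoxy-1,4-benzoquinone | COC1=C(C(C)C)C(=O)C=CC1=O
F3 | step 9 | (3R,10R)-3-hydroxy-12-methoxy-8βH,9βH-abieta-5,12-diene-11,14-dione (endo adduct) | CC1(C)C2=CC[C@H]3C(=O)C(C(C)C)=C(OC)C(=O)[C@H]3[C@@]2(C)CC[C@H]1O
F4 | step 9 | (3R,10S)-3-hydroxy-12-methoxyabieta-5,8,12-triene-11,14-dione | CC1(C)C2=CCC3=C(C(=O)C(OC)=C(C(C)C)C3=O)[C@@]2(C)CC[C@H]1O
F5 | step 13 | methyl (5R,10S)-4-hydroxy-12-methoxy-7,11,14-trioxo-3,4-secoabieta-8,12-dien-3-oate | CC(C)(O)[C@@H]1CC(=O)C2=C(C(=O)C(OC)=C(C(C)C)C2=O)[C@@]1(C)CCC(=O)OC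
F6 | step 14 | (5S,10S)-12-hydroxy-7,11,14-trioxo-3,4-secoabieta-4(18),8,12-trien-3-oic acid | C=C(C)[C@@H]1CC(=O)C2=C(C(=O)C(O)=C(C(C)C)C2=O)[C@@]1(C)CCC(=O)O
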